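**Plan**

- Retrosynthetic cuts, in order: the 18 benzyl ethers and 2 C–Br bonds; C3–B of the catechin unit (unit 3); ring C of unit 3 at C4–C3 and O1–C2 (o-quinone methide + E-alkenylboronate); C4(unit 2)–C6(unit 3); C4(unit 1)–C8(unit 2); the two gallate esters.
- Forward: all rings of the two epicatechin gallate units come from (−)-epicatechin. Unit 1 (4-alkoxy, 8-Br) and unit 2 (4-arylthio) give the 4β→8 dimer. The dimer is joined at C4 to the only free carbon of a pentasubstituted phenol (future ring A of unit 3). Ring C of unit 3 is the only ring made, last, and brings ring B with it.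
- Enabling feature: ring A of unit 3 is a phloroglucinol nucleus in which O1 and the C4-bearing carbon C4a are ortho, so O1=C8a–C4a=C4 is an o-quinone methide and the 2-aryl-3-hydroxypyran ring C is its [4+2] adduct with ArCH=CH–X. The interflavan bond to unit 3 is made before ring C closes, and its position para to O1 (C6) is secured by Br at C8 and benzyl groups on O5 and O7.
- Stereochemistry: C2 and C3 of units 1 and 2 come from (−)-epicatechin; both C4 centres arise by attack anti to the 3-O-galloyl group; C2/C3 of unit 3 are trans from the E alkene, with absolute sense from the enantiopure ligand on boron; C–B goes to C–OH with retention.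

Key step: step 18

Assumption: the isopinocampheyl group of the dienophile is taken, by analogy with peracid epoxidation of alkenyl boronates carrying the same ligand, to leave one alkene face open, and the enantiomer of the ligand is chosen so that this face is the one leading to the (2R,3S) unit; this is to be confirmed on the small phenol precursor.

Short forms: Bn = benzyl; G = 3,4,5-tris(benzyloxy)benzoyl; Tol = 4-methylphenyl; unit 1, 2, 3 = upper, middle, terminal flavan unit.

**Route**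

Step 1
Reactants: 1 (−)-epicatechin
Product: 2 5,7,3′,4′-tetra-O-benzyl-(−)-epicatechin
Conditions: BnBr (4.4 equiv), K2CO3, DMF, 0 °C to rt
Reagents that add atoms: benzyl bromide, BrCc1ccccc1
Why: Williamson etherification of the four phenols only (K2CO3 does not deprotonate the secondary alcohol); C2 and C3 are untouched at low temperature.

Step 2
Reactants: 2 5,7,3′,4′-tetra-O-benzyl-(−)-epicatechin
Product: 3 8-bromo-5,7,3′,4′-tetra-O-benzyl-(−)-epicatechin
Conditions: NBS (1.0 equiv), CH2Cl2, −78 °C to rt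
Reagents that add atoms: N-bromosuccinimide, O=C1CCC(=O)N1Br
Why: Electrophilic aromatic bromination at C8, the most nucleophilic carbon of ring A; the bromine caps the position through which unit 1 could self-condense in steps 8 and 12 and is removed in step 20.

Step 3
Reactants: 3 8-bromo-5,7,3′,4′-tetra-O-benzyl-(−)-epicatechin
Product: 4 8-bromo-4β-(2-ethoxyethoxy)-5,7,3′,4′-tetra-O-benzyl-(−)-epicatechin
Conditions: DDQ (2 equiv), 2-ethoxyethanol (5 equiv), CH2Cl2, rt
Reagents that add atoms: 2-ethoxyethanol, CCOCCO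
Why: Benzylic oxidation by hydride abstraction at C4 (cation stabilised by O5 and O7) and capture by the alcohol anti to the 3-OH; this C4 configuration is lost again when the group leaves in step 8.

Step 4
Reactants: 4 8-bromo-4β-(2-ethoxyethoxy)-5,7,3′,4′-tetra-O-benzyl-(−)-epicatechin; 5 3,4,5-tris(benzyloxy)benzoic acid
Product: 6 8-bromo-4β-(2-ethoxyethoxy)-5,7,3′,4′-tetra-O-benzyl-(−)-epicatechin 3-O-[3,4,5-tris(benzyloxy)benzoate]
Conditions: DCC, DMAP, CH2Cl2, rt
Reagents that add atoms: none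
Why: Steglich esterification of the hindered axial 3-OH; no stereocentre is involved.

Step 5
Reactants: 2 5,7,3′,4′-tetra-O-benzyl-(−)-epicatechin
Product: 7 4β-(2-ethoxyethoxy)-5,7,3′,4′-tetra-O-benzyl-(−)-epicatechin
Conditions: DDQ (2 equiv), 2-ethoxyethanol (5 equiv), CH2Cl2, rt
Reagents that add atoms: 2-ethoxyethanol, CCOCCO
Why: The same DDQ benzylic oxidation and alcohol capture at C4 as in step 3, here on the unit that must keep C8 free.

Step 6
Reactants: 7 4β-(2-ethoxyethoxy)-5,7,3′,4′-tetra-O-benzyl-(−)-epicatechin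
Product: 8 4β-(4-methylphenylthio)-5,7,3′,4′-tetra-O-benzyl-(−)-epicatechin
Conditions: 4-methylbenzenethiol (3 equiv), BF3·OEt2 (0.3 equiv), CH2Cl2, −78 to −40 °C
Reagents that add atoms: 4-methylbenzenethiol, Cc1ccc(S)cc1
Why: Thiolysis-type SN1 exchange: the C4 cation is captured by the thiol anti to the 3-OH to give the 4β thioether, a leaving group that hard Lewis acids do not activate.

Step 7
Reactants: 8 4β-(4-methylphenylthio)-5,7,3′,4′-tetra-O-benzyl-(−)-epicatechin; 5 3,4,5-tris(benzyloxy)benzoic acid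
Product: 9 4β-(4-methylphenylthio)-5,7,3′,4′-tetra-O-benzyl-(−)-epicatechin 3-O-[3,4,5-tris(benzyloxy)benzoate]
Conditions: DCC, DMAP, CH2Cl2, rt
Reagents that add atoms: none
Why: Steglich esterification of the 3-OH; the thioether is inert to carbodiimide and DMAP.

Step 8
Reactants: 6 8-bromo-4β-(2-ethoxyethoxy)-5,7,3′,4′-tetra-O-benzyl-(−)-epicatechin 3-O-[3,4,5-tris(benzyloxy)benzoate]; 9 4β-(4-methylphenylthio)-5,7,3′,4′-tetra-O-benzyl-(−)-epicatechin 3-O-[3,4,5-tris(benzyloxy)benzoate] (1.5 equiv)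
Product: 10 dimer thioether [8-bromo-5,7,3′,4′-tetra-O-benzylepicatechin 3-O-G]-(4β→8)-[4β-(4-methylphenylthio)-5,7,3′,4′-tetra-O-benzylepicatechin 3-O-G]
Conditions: TMSOTf (0.2 equiv), CH2Cl2, −78 to −40 °C; then Et3N
Reagents that add atoms: none
Why: Friedel–Crafts alkylation in which the hard silyl triflate ionises only the 4-alkoxy group of 6, and C8 of 9 (its most nucleophilic free carbon) attacks the cation anti to the 3-O-galloyl group, which can shield the syn face as an acyloxonium bridge, setting the 4β (3,4-trans) centre.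

Step 9
Reactants: 11 3,5-bis(benzyloxy)phenol
Product: 12 2-hydroxy-4,6-bis(benzyloxy)benzaldehyde
Conditions: MgCl2 (2 equiv), Et3N (4 equiv), paraformaldehyde (6 equiv), MeCN, reflux
Reagents that add atoms: formaldehyde (from paraformaldehyde), C=O
Why: Casnati–Skattebøl ortho-formylation through the magnesium phenoxide puts the future C4 only ortho to the free OH (future O1); the two ortho positions are equivalent.

Step 10
Reactants: 12 2-hydroxy-4,6-bis(benzyloxy)benzaldehyde
Product: 13 3-bromo-2-hydroxy-4,6-bis(benzyloxy)benzaldehyde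
Conditions: NBS (1.0 equiv), CH2Cl2, 0 °C
Reagents that add atoms: N-bromosuccinimide, O=C1CCC(=O)N1Br
Why: Electrophilic aromatic bromination, expected by analogy with halogenation of 2-hydroxy-4,6-dialkoxyaryl ketones to enter ortho to the chelated OH (future C8), leaving the carbon between the two benzyloxy groups (future C6) as the only free ring position.

Step 11
Reactants: 13 3-bromo-2-hydroxy-4,6-bis(benzyloxy)benzaldehyde
Product: 15 2-bromo-3,5-bis(benzyloxy)-6-[(4-methylphenylsulfonyl)methyl]phenol, via salicyl alcohol 14 (not isolated)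
Conditions: NaBH4, THF/MeOH, 0 °C; then sodium 4-methylbenzenesulfinate (3 equiv), HCO2H/H2O, rt
Reagents that add atoms: sodium 4-methylbenzenesulfinate, Cc1ccc(cc1)S(=O)[O-].[Na+]
Why: Aldehyde reduction followed by acid-promoted SN1 substitution of the electron-rich salicyl alcohol by the sulfinate sulfur gives a benzylic sulfone that withstands the Lewis acid of step 12 and releases the quinone methide only with base.

Step 12
Reactants: 10 dimer thioether; 15 2-bromo-3,5-bis(benzyloxy)-6-[(4-methylphenylsulfonyl)methyl]phenol (3 equiv)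
Product: 16 dimer of 10 in which the arylthio group is replaced, with 4β configuration, by the 2,6-bis(benzyloxy)-3-bromo-4-hydroxy-5-[(4-methylphenylsulfonyl)methyl]phenyl group
Conditions: AgBF4 (1.5 equiv), 2,6-di-tert-butyl-4-methylpyridine (1.5 equiv), 4 Å MS, CH2Cl2, −78 to 0 °C
Reagents that add atoms: none
Why: Thiophile-promoted Friedel–Crafts alkylation: Ag+ removes the arylthio group and the C4 cation of unit 2 is attacked, anti to the 3-O-galloyl group, by the only unsubstituted ring carbon of 15 (para to the free OH), which sets the 4β→6 connectivity of the trimer.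

Step 13
Reactants: 17 3,4-bis(benzyloxy)benzaldehyde; 18 bis(pinacolato)borylmethane
Product: 19 (E)-2-[2-(3,4-bis(benzyloxy)phenyl)ethenyl]-4,4,5,5-tetramethyl-1,3,2-dioxaborolane
Conditions: lithium 2,2,6,6-tetramethylpiperidide (LiTMP, 1.2 equiv), THF, 0 °C; then 17, −78 °C to rt
Reagents that add atoms: none
Why: Boron-Wittig olefination (addition of the lithiated geminal bis(boronate) to the aldehyde, then syn elimination of the O–B unit) should give the E alkenylboronate.

Step 14
Reactants: 19 (E)-alkenyl pinacol boronate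
Product: 20 (E)-[2-(3,4-bis(benzyloxy)phenyl)ethenyl]boronic acid
Conditions: NaIO4 (3 equiv), NH4OAc, acetone/H2O, rt
Reagents that add atoms: water, O
Why: Hydrolysis of the boronic ester driven by periodate cleavage of the released pinacol; the alkene geometry is not affected.

Step 15
Reactants: 21 isopinocampheylamine
Product: 22 dibenzyl N-isopinocampheyliminodiacetate
Conditions: benzyl bromoacetate (2.5 equiv), K2CO3, NaI (cat.), MeCN, 70 °C
Reagents that add atoms: benzyl bromoacetate, BrCC(=O)OCc1ccccc1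
Why: Double SN2 N-alkylation of the primary amine; the pinane stereocentres are not involved.

Step 16
Reactants: 22 dibenzyl N-isopinocampheyliminodiacetate
Product: 23 N-isopinocampheyliminodiacetic acid
Conditions: H2 (1 atm), Pd/C, MeOH, rt
Reagents that add atoms: none
Why: Hydrogenolysis of the two benzyl esters gives the salt-free diacid ligand.

Step 17
Reactants: 20 (E)-alkenylboronic acid; 23 N-isopinocampheyliminodiacetic acid
Product: 24 2-[(E)-2-(3,4-bis(benzyloxy)phenyl)ethenyl]-6-isopinocampheyl-1,3,6,2-dioxazaborocane-4,8-dione (N→B coordinated; SMILES drawn without the dative bond)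
Conditions: toluene/DMSO (10:1), reflux, Dean–Stark trap
Reagents that add atoms: none
Why: Dehydrative condensation of a boronic acid with an N-alkyliminodiacetic acid, as for N-methyliminodiacetic acid boronates, gives the tetracoordinate boronate with the E geometry retained.

Step 18
Reactants: 16 sulfonylmethyl phenol of the dimer; 24 (E)-alkenyl iminodiacetate boronate (3 equiv; enantiomer chosen for the configuration of unit 3 in 26)
Product: 26 protected trimer boronate (boron at C3 of the 2S-configured 2,3-trans unit 3), via o-quinone methide 25 (not isolated)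
Conditions: K3PO4 (anhydrous, powdered, 3 equiv), 4 Å MS, THF (0.02 M in 16), 25 to 60 °C
Reagents that add atoms: none
Why: Proposed new method: K3PO4 deprotonates the only free phenol of 16 and the phenoxide expels 4-methylbenzenesulfinate (1,4-elimination) to give o-quinone methide 25 (O1=C8a–C4a=C4 of the future ring C), whose electrophilic CH2 bonds to the boron-bearing alkene carbon of 24 while O1 bonds to the benzylic carbon in one asynchronous inverse-electron-demand oxa-[4+2] transition state, the stepwise limit being a zwitterion whose positive charge at the future C2 is stabilised by the 3,4-bis(benzyloxy)phenyl ring and the adjacent C–B bond. The closest known reaction types are the hetero-Diels–Alder additions of o-quinone methides (including those released by base from 2-(sulfonylmethyl)phenols) to β-substituted electron-rich styrenes, which give 2,3-trans-2-aryl-3-substituted chromans, and the face-selective peracid epoxidation of alkenyl boronates carrying the same pinene-derived iminodiacetate; an alkenyl boronate has not been used as the 2π partner of an o-quinone methide. Ring C, the only ring formed, closes by intermolecular [4π+2π] cycloaddition that makes C4–C3 and O1–C2 together. C2 and C3 arise trans because both bonds form on one face of the E alkene without bond rotation, and their absolute sense should come from the isopinocampheyl group on nitrogen, which lies next to the B–C=C unit and covers one alkene face. The step needs a single quinone methide (secured by the benzyl ethers on O5 and O7, so only O1 can take part), one orientation (secured by the donor aryl group on the carbon that becomes C2 and by tetracoordinate boron on the carbon that becomes C3, which also cannot bind the phenoxide and so closes the alkenyl-transfer pathway of tricoordinate boronates), and chemoselectivity against the other electron-rich rings and against dimerisation of 25 (secured by the bromine at C8, slow release of 25 by the insoluble base, dilution and excess 24).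

Step 19
Reactants: 26 protected trimer carrying boron at C3 of unit 3
Product: 27 [8-bromo-5,7,3′,4′-tetra-O-benzylepicatechin 3-O-G]-(4β→8)-[5,7,3′,4′-tetra-O-benzylepicatechin 3-O-G]-(4β→6)-[8-bromo-5,7,3′,4′-tetra-O-benzyl-(+)-catechin]
Conditions: aq NaHCO3, THF/MeOH, 45 °C; then 30% H2O2, 0 °C to rt
Reagents that add atoms: hydrogen peroxide, OO
Why: Mild hydrolysis of the iminodiacetate cage and oxidation of the C–B bond (1,2-shift of C3 from boron to oxygen, with retention) give the 3-OH trans to the 2-aryl group, under conditions the hindered aryl esters should survive.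

Step 20
Reactants: 27 protected trimer
Product: 28 (−)-epicatechin 3-O-gallate-(4β→8)-(−)-epicatechin 3-O-gallate-(4β→6)-(+)-catechin (CNP0154615.1)
Conditions: H2 (1 atm), Pd(OH)2/C, Et3N (2.5 equiv), THF/MeOH/H2O, rt; filtration, Sephadex LH-20
Reagents that add atoms: none
Why: Hydrogenolysis of the eighteen benzyl ethers and both aryl C–Br bonds touches no stereocentre, and the amine takes up HBr so that the acid-labile interflavan bonds are not cleaved.

**Compound list**

1 | (−)-epicatechin, (2R,3R) | O[C@@H]1Cc2c(O)cc(O)cc2O[C@@H]1c1ccc(O)c(O)c1 | starting material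
2 | 5,7,3′,4′-tetra-O-benzyl-(−)-epicatechin | O[C@@H]1Cc2c(OCc5ccccc5)cc(OCc5ccccc5)cc2O[C@@H]1c1ccc(OCc5ccccc5)c(OCc5ccccc5)c1 | intermediate
3 | 8-bromo-5,7,3′,4′-tetra-O-benzyl-(−)-epicatechin | O[C@@H]1Cc2c(OCc5ccccc5)cc(OCc5ccccc5)c(Br)c2O[C@@H]1c1ccc(OCc5ccccc5)c(OCc5ccccc5)c1 | intermediate
4 | 8-bromo-4β-(2-ethoxyethoxy)-5,7,3′,4′-tetra-O-benzyl-(−)-epicatechin (3,4-trans) | O[C@@H]1[C@@H](OCCOCC)c2c(OCc5ccccc5)cc(OCc5ccccc5)c(Br)c2O[C@@H]1c1ccc(OCc5ccccc5)c(OCc5ccccc5)c1 | intermediate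
5 | 3,4,5-tris(benzyloxy)benzoic acid | OC(=O)c1cc(OCc5ccccc5)c(OCc5ccccc5)c(OCc5ccccc5)c1 | starting material
6 | 8-bromo-4β-(2-ethoxyethoxy)-5,7,3′,4′-tetra-O-benzyl-(−)-epicatechin 3-O-[3,4,5-tris(benzyloxy)benzoate] | O=C(O[C@@H]1[C@@H](OCCOCC)c2c(OCc5ccccc5)cc(OCc5ccccc5)c(Br)c2O[C@@H]1c1ccc(OCc5ccccc5)c(OCc5ccccc5)c1)c1cc(OCc5ccccc5)c(OCc5ccccc5)c(OCc5ccccc5)c1 | intermediate
7 | 4β-(2-ethoxyethoxy)-5,7,3′,4′-tetra-O-benzyl-(−)-epicatechin | O[C@@H]1[C@@H](OCCOCC)c2c(OCc5ccccc5)cc(OCc5ccccc5)cc2O[C@@H]1c1ccc(OCc5ccccc5)c(OCc5ccccc5)c1 | intermediate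
8 | 4β-(4-methylphenylthio)-5,7,3′,4′-tetra-O-benzyl-(−)-epicatechin | O[C@@H]1[C@@H](Sc2ccc(C)cc2)c2c(OCc5ccccc5)cc(OCc5ccccc5)cc2O[C@@H]1c1ccc(OCc5ccccc5)c(OCc5ccccc5)c1 | intermediate
9 | 4β-(4-methylphenylthio)-5,7,3′,4′-tetra-O-benzyl-(−)-epicatechin 3-O-[3,4,5-tris(benzyloxy)benzoate] | O=C(O[C@@H]1[C@@H](Sc2ccc(C)cc2)c2c(OCc5ccccc5)cc(OCc5ccccc5)cc2O[C@@H]1c1ccc(OCc5ccccc5)c(OCc5ccccc5)c1)c1cc(OCc5ccccc5)c(OCc5ccccc5)c(OCc5ccccc5)c1 | intermediate
10 | dimer thioether: [8-bromo-5,7,3′,4′-tetra-O-benzylepicatechin 3-O-G]-(4β→8)-[4β-(4-methylphenylthio)-5,7,3′,4′-tetra-O-benzylepicatechin 3-O-G] | O=C(O[C@@H]1[C@@H](c2c(OCc5ccccc5)cc(OCc5ccccc5)c3c2O[C@H](c2ccc(OCc5ccccc5)c(OCc5ccccc5)c2)[C@H](OC(=O)c2cc(OCc5ccccc5)c(OCc5ccccc5)c(OCc5ccccc5)c2)[C@H]3Sc2ccc(C)cc2)c2c(OCc5ccccc5)cc(OCc5ccccc5)c(Br)c2O[C@@H]1c1ccc(OCc5ccccc5)c(OCc5ccccc5)c1)c1cc(OCc5ccccc5)c(OCc5ccccc5)c(OCc5ccccc5)c1 | intermediate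
11 | 3,5-bis(benzyloxy)phenol | Oc1cc(OCc5ccccc5)cc(OCc5ccccc5)c1 | starting material
12 | 2-hydroxy-4,6-bis(benzyloxy)benzaldehyde | O=Cc1c(O)cc(OCc5ccccc5)cc1OCc5ccccc5 | intermediate
13 | 3-bromo-2-hydroxy-4,6-bis(benzyloxy)benzaldehyde | O=Cc1c(O)c(Br)c(OCc5ccccc5)cc1OCc5ccccc5 | intermediate
14 | 2-bromo-3,5-bis(benzyloxy)-6-(hydroxymethyl)phenol | OCc1c(O)c(Br)c(OCc5ccccc5)cc1OCc5ccccc5 | intermediate
15 | 2-bromo-3,5-bis(benzyloxy)-6-[(4-methylphenylsulfonyl)methyl]phenol | Cc1ccc(cc1)S(=O)(=O)Cc1c(O)c(Br)c(OCc5ccccc5)cc1OCc5ccccc5 | intermediate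
16 | [8-bromo-5,7,3′,4′-tetra-O-benzylepicatechin 3-O-G]-(4β→8)-[5,7,3′,4′-tetra-O-benzylepicatechin 3-O-G] bearing at C4 of unit 2 (4β) the 2,6-bis(benzyloxy)-3-bromo-4-hydroxy-5-[(4-methylphenylsulfonyl)methyl]phenyl group | O=C(O[C@@H]1[C@@H](c2c(OCc5ccccc5)cc(OCc5ccccc5)c3c2O[C@H](c2ccc(OCc5ccccc5)c(OCc5ccccc5)c2)[C@H](OC(=O)c2cc(OCc5ccccc5)c(OCc5ccccc5)c(OCc5ccccc5)c2)[C@H]3c2c(OCc5ccccc5)c(Br)c(O)c(CS(=O)(=O)c4ccc(C)cc4)c2OCc5ccccc5)c2c(OCc5ccccc5)cc(OCc5ccccc5)c(Br)c2O[C@@H]1c1ccc(OCc5ccccc5)c(OCc5ccccc5)c1)c1cc(OCc5ccccc5)c(OCc5ccccc5)c(OCc5ccccc5)c1 | intermediate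
17 | 3,4-bis(benzyloxy)benzaldehyde | O=Cc1ccc(OCc5ccccc5)c(OCc5ccccc5)c1 | starting material
18 | bis(pinacolato)borylmethane, 2,2′-methylenebis(4,4,5,5-tetramethyl-1,3,2-dioxaborolane) | CC1(C)OB(CB2OC(C)(C)C(C)(C)O2)OC1(C)C | starting material
19 | (E)-2-[2-(3,4-bis(benzyloxy)phenyl)ethenyl]-4,4,5,5-tetramethyl-1,3,2-dioxaborolane | CC1(C)OB(/C=C/c2ccc(OCc5ccccc5)c(OCc5ccccc5)c2)OC1(C)C | intermediate
20 | (E)-[2-(3,4-bis(benzyloxy)phenyl)ethenyl]boronic acid | OB(O)/C=C/c1ccc(OCc5ccccc5)c(OCc5ccccc5)c1 | intermediate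
21 | isopinocampheylamine (one enantiomer; pinane stereocentres left unspecified in the SMILES of 21–24, 26 and F3) | NC1CC2CC(C1C)C2(C)C | starting material
22 | dibenzyl N-isopinocampheyliminodiacetate | O=C(CN(CC(=O)OCc5ccccc5)C1CC2CC(C1C)C2(C)C)OCc5ccccc5 | intermediate
23 | N-isopinocampheyliminodiacetic acid | OC(=O)CN(CC(=O)O)C1CC2CC(C1C)C2(C)C | intermediate
24 | 2-[(E)-2-(3,4-bis(benzyloxy)phenyl)ethenyl]-6-isopinocampheyl-1,3,6,2-dioxazaborocane-4,8-dione (dative N→B bond not drawn) | O=C1CN(CC(=O)OB(O1)/C=C/c1ccc(OCc5ccccc5)c(OCc5ccccc5)c1)C1CC2CC(C1C)C2(C)C | intermediate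
25 | o-quinone methide of 16: the phenol ring turned into a 3,5-bis(benzyloxy)-2-bromo-6-methylenecyclohexa-2,4-dien-1-one carrying the dimer at C4 of that ring | O=C(O[C@@H]1[C@@H](c2c(OCc5ccccc5)cc(OCc5ccccc5)c3c2O[C@H](c2ccc(OCc5ccccc5)c(OCc5ccccc5)c2)[C@H](OC(=O)c2cc(OCc5ccccc5)c(OCc5ccccc5)c(OCc5ccccc5)c2)[C@H]3C2=C(OCc5ccccc5)C(=C)C(=O)C(Br)=C2OCc5ccccc5)c2c(OCc5ccccc5)cc(OCc5ccccc5)c(Br)c2O[C@@H]1c1ccc(OCc5ccccc5)c(OCc5ccccc5)c1)c1cc(OCc5ccccc5)c(OCc5ccccc5)c(OCc5ccccc5)c1 | intermediate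
26 | protected trimer with the isopinocampheyliminodiacetate boronate at C3 of unit 3 (unit 3: 8-bromo-5,7,3′,4′-tetra-O-benzyl, 2S, 2,3-trans, linked at C6) | O=C(O[C@@H]1[C@@H](c2c(OCc5ccccc5)cc(OCc5ccccc5)c3c2O[C@H](c2ccc(OCc5ccccc5)c(OCc5ccccc5)c2)[C@H](OC(=O)c2cc(OCc5ccccc5)c(OCc5ccccc5)c(OCc5ccccc5)c2)[C@H]3c2c(OCc5ccccc5)c(Br)c3c(c2OCc5ccccc5)C[C@H](B4OC(=O)CN(C6CC7CC(C6C)C7(C)C)CC(=O)O4)[C@@H](c2ccc(OCc5ccccc5)c(OCc5ccccc5)c2)O3)c2c(OCc5ccccc5)cc(OCc5ccccc5)c(Br)c2O[C@@H]1c1ccc(OCc5ccccc5)c(OCc5ccccc5)c1)c1cc(OCc5ccccc5)c(OCc5ccccc5)c(OCc5ccccc5)c1 | intermediate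
27 | [8-bromo-5,7,3′,4′-tetra-O-benzylepicatechin 3-O-G]-(4β→8)-[5,7,3′,4′-tetra-O-benzylepicatechin 3-O-G]-(4β→6)-[8-bromo-5,7,3′,4′-tetra-O-benzyl-(+)-catechin] | O=C(O[C@@H]1[C@@H](c2c(OCc5ccccc5)cc(OCc5ccccc5)c3c2O[C@H](c2ccc(OCc5ccccc5)c(OCc5ccccc5)c2)[C@H](OC(=O)c2cc(OCc5ccccc5)c(OCc5ccccc5)c(OCc5ccccc5)c2)[C@H]3c2c(OCc5ccccc5)c(Br)c3c(c2OCc5ccccc5)C[C@H](O)[C@@H](c2ccc(OCc5ccccc5)c(OCc5ccccc5)c2)O3)c2c(OCc5ccccc5)cc(OCc5ccccc5)c(Br)c2O[C@@H]1c1ccc(OCc5ccccc5)c(OCc5ccccc5)c1)c1cc(OCc5ccccc5)c(OCc5ccccc5)c(OCc5ccccc5)c1 | intermediate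
28 | (−)-epicatechin 3-O-gallate-(4β→8)-(−)-epicatechin 3-O-gallate-(4β→6)-(+)-catechin; unit 1 (2R,3R,4R), unit 2 (2R,3R,4S), unit 3 (2R,3S) | O=C(O[C@@H]1[C@@H](c2c(O)cc(O)c3c2O[C@H](c2ccc(O)c(O)c2)[C@H](OC(=O)c2cc(O)c(O)c(O)c2)[C@H]3c2c(O)cc3c(c2O)C[C@H](O)[C@@H](c2ccc(O)c(O)c2)O3)c2c(O)cc(O)cc2O[C@@H]1c1ccc(O)c(O)c1)c1cc(O)c(O)c(O)c1 | target

**Step count and risks**

Total step count: 20. Longest linear sequence: 9 steps (1, 2, 3, 4, 8, 12, 18, 19, 20).

Steps most likely to fail:

1. Step 18 (proposed new method). The quinone methide may be consumed by dimerisation, by re-addition of sulfinate or by attack of a neighbouring electron-rich ring faster than the hindered alkenyl boronate adds, and the ligand may discriminate the two alkene faces poorly. The fallback uses known reaction types only, sets out from 10 and comes back at 27. Commercial (+)-catechin is benzylated (BnBr, K2CO3, DMF) to 5,7,3′,4′-tetra-O-benzyl-(+)-catechin F1, which is brominated at C8 (NBS, CH2Cl2) to 8-bromo-5,7,3′,4′-tetra-O-benzyl-(+)-catechin F2. F2 is then alkylated at C6, its only free ring-A carbon, by the C4 cation released from 10 with AgBF4 as in step 12. The product is 27, and ring C of unit 3 then comes from the chiral pool instead of the cycloaddition.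

2. Step 12. Attack by the hindered, bromine- and sulfone-deactivated ring of 15 may be slower than self-condensation of the cation from 10 through the free C6 positions of units 1 and 2, or than loss of a proton to the flavene. The fallback sets out from 15 and comes back at 26, with the two C–C bond constructions in the opposite order. Phenol 15 is first annulated with 24 (K3PO4, THF, as in step 18) to the small chroman boronate (2S,2,3-trans)-8-bromo-5,7-bis(benzyloxy)-2-[3,4-bis(benzyloxy)phenyl]chroman-3-yl isopinocampheyliminodiacetate boronate F3, a C6 nucleophile of the established 8-bromoflavan type. F3 is then joined to the cation from 10 (AgBF4, 2,6-di-tert-butyl-4-methylpyridine, CH2Cl2), which gives 26 directly; this fallback still relies on the cycloaddition, now on a small substrate.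

3. Step 19. Opening of the bulky boronate cage may be incomplete in the poorly water-miscible medium, or the two gallate esters may be cleaved or migrate under prolonged basic peroxide treatment. The fallback sets out from 26 and comes back at 27, with cage removal and oxidation separated. The ligand is exchanged for pinacol (pinacol, NaHCO3, MeOH/THF, 45 °C) to give the pinacol boronate of the protected trimer F4, which is then oxidised under near-neutral conditions (NaBO3·4H2O, THF/H2O, rt) with retention to 27.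

**Further compounds**

F1 | step 18 | 5,7,3′,4′-tetra-O-benzyl-(+)-catechin | O[C@H]1Cc2c(OCc5ccccc5)cc(OCc5ccccc5)cc2O[C@@H]1c1ccc(OCc5ccccc5)c(OCc5ccccc5)c1
F2 | step 18 | 8-bromo-5,7,3′,4′-tetra-O-benzyl-(+)-catechin | O[C@H]1Cc2c(OCc5ccccc5)cc(OCc5ccccc5)c(Br)c2O[C@@H]1c1ccc(OCc5ccccc5)c(OCc5ccccc5)c1
F3 | step 12 | (2S,2,3-trans)-8-bromo-5,7-bis(benzyloxy)-2-[3,4-bis(benzyloxy)phenyl]chroman-3-yl isopinocampheyliminodiacetate boronate | c1c(OCc5ccccc5)c(Br)c3c(c1OCc5ccccc5)C[C@H](B4OC(=O)CN(C6CC7CC(C6C)C7(C)C)CC(=O)O4)[C@@H](c2ccc(OCc5ccccc5)c(OCc5ccccc5)c2)O3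
F4 | step 19 | pinacol boronate analogue of 26 (4,4,5,5-tetramethyl-1,3,2-dioxaborolan-2-yl at C3 of unit 3) | O=C(O[C@@H]1[C@@H](c2c(OCc5ccccc5)cc(OCc5ccccc5)c3c2O[C@H](c2ccc(OCc5ccccc5)c(OCc5ccccc5)c2)[C@H](OC(=O)c2cc(OCc5ccccc5)c(OCc5ccccc5)c(OCc5ccccc5)c2)[C@H]3c2c(OCc5ccccc5)c(Br)c3c(c2OCc5ccccc5)C[C@H](B4OC(C)(C)C(C)(C)O4)[C@@H](c2ccc(OCc5ccccc5)c(OCc5ccccc5)c2)O3)c2c(OCc5ccccc5)cc(OCc5ccccc5)c(Br)c2O[C@@H]1c1ccc(OCc5ccccc5)c(OCc5ccccc5)c1)c1cc(OCc5ccccc5)c(OCc5ccccc5)c(OCc5ccccc5)c1
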